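The target's cyclohexene ring contains a γ,δ-unsaturated acid, HO2C–C4–C5–C6=C7, in which C4 and C5 are adjacent quaternary stereocentres. The route rests on cutting C4–C5 as a retro-Ireland–Claisen: the C4 carboxyl is tied as a δ-lactone to a tertiary C7 carbinol that bears methyl and an (E,E)-dienyl arm. In one operation the lactone silyl ketene acetal makes C4–C5, fixes both quaternary centres, breaks O–C7, installs C6=C7 and exchanges the six-membered lactone for the six-membered carbocycle. The precursor is a trans-fused cyclopentane δ-lactone with a dioxolane at C2, built enantiopure from (S)-4-silyloxycyclopentenone by two trans-selective conjugate additions.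

Key step: step 12

Assumption: every intermediate keeps the target's ring numbering (C1 = CHEt, C2 = C=O or ketal carbon, C3 = CHMe, C3a, C7a; C4 = ester α-carbon; C7 = carbon on C7a); α/β refer to the flat drawing with C3a–H β.
Assumption: C4 is carried as a mixture of epimers from 9 to 21 and is left undefined in the SMILES, because step 12 planarises it; C7 in 18 is likewise a mixture.
Assumption: 1 and 14 are taken as catalogue compounds.
Remark: in the resting half-chair of lactone 21 the dienyl arm is equatorial (cis to C7a–H); it becomes axial only in the reactive boat.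

Step 1
Reactants: 1 (4S)-4-[(tert-butyldimethylsilyl)oxy]cyclopent-2-en-1-one
Product: 2 (4S)-4-[(tert-butyldimethylsilyl)oxy]-2-iodocyclopent-2-en-1-one
Conditions: I2, pyridine, CH2Cl2, 0 → 23 °C
Reagents that add atoms: iodine, II
Why: α-Iodination of the enone by pyridine conjugate addition, iodination of the enolate and loss of pyridine (Baylis–Hillman-type mechanism) should leave the C3a silyloxy stereocentre untouched.

Step 2
Reactants: 2 (4S)-4-[(tert-butyldimethylsilyl)oxy]-2-iodocyclopent-2-en-1-one
Product: 3 (4S)-4-[(tert-butyldimethylsilyl)oxy]-2-ethylcyclopent-2-en-1-one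
Conditions: Et2Zn, PdCl2(dppf) (5 mol %), THF–DMF, 0 → 23 °C
Reagents that add atoms: diethylzinc, CC[Zn]CC
Why: Negishi coupling of the α-iodoenone with the dialkylzinc should place the C1 ethyl group under neutral conditions without forming a stereocentre, so that no enolate ethylation is needed later.

Step 3
Reactants: 3 (4S)-4-[(tert-butyldimethylsilyl)oxy]-2-ethylcyclopent-2-en-1-one
Product: 6 (4R,5S)-4-ethenyl-5-ethylcyclopent-2-en-1-one, via trimethylsilyl enol ether 4 (not isolated), via β-silyloxy ketone 5 (not isolated)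
Conditions: CH2=CHMgBr, CuBr·SMe2 (10 mol %), TMSCl, THF, −78 °C; aq. HCl work-up; DBU, CH2Cl2, 0 °C
Reagents that add atoms: vinylmagnesium bromide, C=C[Mg]Br
Why: Copper-catalysed, silyl-chloride-accelerated conjugate addition should deliver vinyl trans to the C3a silyloxy group and so set C7a, after which E1cB loss of silanol from the β-silyloxy ketone unveils the C3=C3a enone while C1 equilibrates to the trans (α-ethyl) epimer.

Step 4
Reactants: 7 methyl butanoate
Product: 8 1-methoxy-1-(trimethylsilyloxy)but-1-ene (E/Z mixture)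
Conditions: LDA, THF, −78 °C; TMSCl
Reagents that add atoms: chlorotrimethylsilane, C[Si](C)(C)Cl
Why: Kinetic ester enolisation and O-silylation should give the silyl ketene acetal, whose geometry is irrelevant because C4 is planarised again in step 12.

Step 5
Reactants: 6 (4R,5S)-4-ethenyl-5-ethylcyclopent-2-en-1-one; 8 1-methoxy-1-(trimethylsilyloxy)but-1-ene
Product: 10 methyl 2-(2-ethenyl-3-ethyl-5-methyl-4-oxocyclopentyl)butanoate (all-trans ring; C4 epimers), via enol silane 9 (not isolated)
Conditions: Tf2NH (2 mol %), CH2Cl2, −78 °C; then MeI, BnMe3NF, THF, −40 → 0 °C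
Reagents that add atoms: iodomethane, CI
Why: The Mukaiyama–Michael addition should bring the ketene acetal to C3a anti to the C7a vinyl group, and the regiodefined enol silane is then methylated at C3 as its ammonium enolate (fluoride-mediated alkylation) anti to the new C3a side chain, which completes the all-trans ring.

Step 6
Reactants: 10 methyl 2-(2-ethenyl-3-ethyl-5-methyl-4-oxocyclopentyl)butanoate
Product: 11 C2 ethylene ketal of 10
Conditions: (TMSOCH2)2, TMSOTf (5 mol %), CH2Cl2, −78 → −20 °C
Reagents that add atoms: 1,2-bis(trimethylsilyloxy)ethane, C[Si](C)(C)OCCO[Si](C)(C)C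
Why: Silyl-triflate-catalysed ketalisation with the bis-silyl ether should mask the hindered C2 ketone, the only ketone present, with C1 and C3 remaining in their preferred trans arrangement.

Step 7
Reactants: 11 C2 ethylene ketal of 10
Product: 13 C7 aldehyde (formyl on C7a; ketal and ester retained), via secondary ozonide 12 (not isolated)
Conditions: O3, CH2Cl2, −78 °C; PPh3, → 23 °C
Reagents that add atoms: ozone, [O-][O+]=O
Why: Ozonolysis with reductive work-up should cleave the only alkene to the aldehyde, whose epimerisable C7a already sits in the favoured trans,trans arrangement.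

Step 8
Reactants: 14 (E)-but-1-en-3-yn-1-ylbenzene
Product: 16 [(1E,3E)-3-ethyl-4-iodobuta-1,3-dien-1-yl]benzene, via dienylcopper 15 (not isolated)
Conditions: EtMgBr, CuBr·SMe2, Et2O–Me2S, −45 → −25 °C; I2, THF, −50 → 0 °C
Reagents that add atoms: ethylmagnesium bromide, CC[Mg]Br; iodine, II
Why: syn-Carbocupration of the terminal alkyne should put ethyl on the internal carbon and copper cis to it on the terminal one, and iodinolysis with retention gives the dienyl iodide with ethyl cis to iodine.

Step 9
Reactants: 13 C7 aldehyde; 16 [(1E,3E)-3-ethyl-4-iodobuta-1,3-dien-1-yl]benzene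
Product: 18 dienyl carbinol (C7 epimers), via dienylchromium dichloride 17 (not isolated)
Conditions: CrCl2, NiCl2 (1 mol %), DMSO, 23 °C
Reagents that add atoms: none
Why: The Nozaki–Hiyama–Kishi reaction should add the alkenylchromium species to the aldehyde alone, with retention of alkene geometry and tolerance of ester and ketal, and the carbinol configuration is irrelevant because it is oxidised next.

Step 10
Reactants: 18 dienyl carbinol
Product: 19 dienone ((2E,4E)-3-ethyl-5-phenylpenta-2,4-dienoyl on C7a)
Conditions: DMP, CH2Cl2, 23 °C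
Reagents that add atoms: none
Why: Dess–Martin oxidation of the dienylic alcohol should give the ketone without touching the ketal, the ester or the alkene geometry.

Step 11
Reactants: 19 dienone
Product: 21 ketal-protected trans-fused dienyl δ-lactone (C4 epimers), via hydroxy ester 20 (not isolated)
Conditions: MeLi, CeCl3, THF, −78 → 23 °C
Reagents that add atoms: methyllithium, [Li]C
Why: 1,2-Addition of the non-basic methylcerium reagent should follow the Felkin–Anh model with C3a (branched ester side chain) as the large group, so that methyl enters anti to the C7a–C3a bond from the C1 flank and sets C7 with the dienyl arm cis to C7a–H, after which the tertiary alkoxide closes the δ-lactone on the methyl ester.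

Step 12
Reactants: 21 ketal-protected trans-fused dienyl δ-lactone
Product: 24 C2 ethylene ketal of the target acid, via silyl ketene acetal 22 (not isolated), via silyl ester 23 (not isolated)
Conditions: KHMDS, TBSCl, DMPU–THF, −78 °C; PhMe, 110 °C; AcOH, THF–H2O, 23 °C
Reagents that add atoms: none
Why: KHMDS removes the only acidic proton (C4–H) and O-silylation gives the ring-locked silyl ketene acetal, which should undergo a concerted [3,3] Ireland–Claisen shift in which C4–C5 forms as O–C7 breaks, the reaction type known for 6-alkenyl δ-lactones that rearrange through a boat. The carbocycle C3a–C4–C5–C6–C7–C7a is closed by this suprafacial sigmatropic C4–C5 bond formation, with O and C(OSi) leaving the ring as the exocyclic silyl ester while C5 and C6 enter it, so a six-membered oxacycle is exchanged for a six-membered carbocycle. Because C4 and C7 stay linked through C3a–C7a, only a boat-type (bicyclo[2.2.2]-like) transition state is possible, in which the dienyl arm, equatorial in the resting half-chair, becomes the flagpole substituent. C4 is set by the C7 configuration, since the arm can bond only to the lactone face of C4 that carries C7a–H, which leaves the carboxyl β on the face that held the C7–O bond. C5 is set by the (E) geometry of C5=C6 read through the enforced boat, which turns ethyl (cis to C7) α and styryl β, cis to the carboxyl. The step needs clean C4 enolisation (the dioxolane takes the C2 α-protons out of play) and a pericyclic shift faster than ionisation of the tertiary dienylic C7–O bond, which in-situ silylation and a non-polar solvent at the lowest workable temperature should favour.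

Step 13
Reactants: 24 C2 ethylene ketal of the target acid
Product: 25 (1S,3S,3aR,4R,5S,7aR)-1,4,5-triethyl-3,7-dimethyl-2-oxo-5-[(E)-2-phenylethenyl]-2,3,3a,4,5,7a-hexahydro-1H-indene-4-carboxylic acid
Conditions: 2 M HCl, THF, 45 °C
Reagents that add atoms: water, O
Why: Acid-catalysed hydrolysis of the dioxolane should free the C2 ketone, with C1 and C3 already in the thermodynamically preferred all-trans arrangement and the ring fusion and quaternary centres not epimerisable.

Compound list
1 | (4S)-4-[(tert-butyldimethylsilyl)oxy]cyclopent-2-en-1-one | O=C1C[C@H](O[Si](C)(C)C(C)(C)C)C=C1 | starting material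
2 | (4S)-4-[(tert-butyldimethylsilyl)oxy]-2-iodocyclopent-2-en-1-one | O=C1C[C@H](O[Si](C)(C)C(C)(C)C)C=C1I | intermediate
3 | (4S)-4-[(tert-butyldimethylsilyl)oxy]-2-ethylcyclopent-2-en-1-one | O=C1C[C@H](O[Si](C)(C)C(C)(C)C)C=C1CC | intermediate
4 | (3S,4S)-4-[(tert-butyldimethylsilyl)oxy]-3-ethenyl-2-ethyl-1-(trimethylsilyloxy)cyclopent-1-ene (vinyl trans to OTBS) | CCC1=C(O[Si](C)(C)C)C[C@H](O[Si](C)(C)C(C)(C)C)[C@H]1C=C | intermediate (not isolated)
5 | (3S,4S)-4-[(tert-butyldimethylsilyl)oxy]-3-ethenyl-2-ethylcyclopentan-1-one (vinyl trans to OTBS; C2 epimers) | CCC1C(=O)C[C@H](O[Si](C)(C)C(C)(C)C)[C@H]1C=C | intermediate (not isolated)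
6 | (4R,5S)-4-ethenyl-5-ethylcyclopent-2-en-1-one (trans) | CC[C@@H]1C(=O)C=C[C@H]1C=C | intermediate
7 | methyl butanoate | CCCC(=O)OC | starting material
8 | 1-methoxy-1-(trimethylsilyloxy)but-1-ene (E/Z mixture) | CCC=C(OC)O[Si](C)(C)C | intermediate
9 | C2=C3 trimethylsilyl enol ether of the Michael adduct (1α-ethyl, 7aβ-ethenyl, 3aα-CH(Et)CO2Me; C4 epimers) | CC[C@@H]1C(O[Si](C)(C)C)=C[C@H](C(CC)C(=O)OC)[C@H]1C=C | intermediate (not isolated)
10 | methyl 2-(2-ethenyl-3-ethyl-5-methyl-4-oxocyclopentyl)butanoate, all-trans ring (1α-Et, 3β-Me, 3aβ-H, 7aα-H; C4 epimers) | CC[C@@H]1C(=O)[C@@H](C)[C@H](C(CC)C(=O)OC)[C@H]1C=C | intermediate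
11 | C2 ethylene ketal (1,3-dioxolane) of 10 | CC[C@@H]1C2(OCCO2)[C@@H](C)[C@H](C(CC)C(=O)OC)[C@H]1C=C | intermediate
12 | secondary ozonide of 11 (1,2,4-trioxolan-3-yl on C7a) | CC[C@@H]1C2(OCCO2)[C@@H](C)[C@H](C(CC)C(=O)OC)[C@H]1C1OOCO1 | intermediate (not isolated)
13 | C7 aldehyde: formyl on C7a, C2 dioxolane, methyl ester side chain on C3a (all-trans ring; C4 epimers) | CC[C@@H]1C2(OCCO2)[C@@H](C)[C@H](C(CC)C(=O)OC)[C@H]1C=O | intermediate
14 | (E)-but-1-en-3-yn-1-ylbenzene | C#C/C=C/c1ccccc1 | starting material
15 | [(1E,3E)-2-ethyl-4-phenylbuta-1,3-dien-1-yl]copper | [Cu]/C=C(CC)/C=C/c1ccccc1 | intermediate (not isolated)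
16 | [(1E,3E)-3-ethyl-4-iodobuta-1,3-dien-1-yl]benzene (ethyl cis to iodine) | I/C=C(CC)/C=C/c1ccccc1 | intermediate
17 | [(1E,3E)-2-ethyl-4-phenylbuta-1,3-dien-1-yl]chromium(III) dichloride | Cl[Cr](Cl)/C=C(CC)/C=C/c1ccccc1 | intermediate (not isolated)
18 | dienyl carbinol: C7(H)(OH) bearing the (1E,3E)-2-ethyl-4-phenylbuta-1,3-dienyl arm (C7 and C4 epimers) | CC[C@@H]1C2(OCCO2)[C@@H](C)[C@H](C(CC)C(=O)OC)[C@H]1C(O)/C=C(CC)/C=C/c1ccccc1 | intermediate
19 | dienone: (2E,4E)-3-ethyl-5-phenylpenta-2,4-dienoyl group on C7a (C4 epimers) | CC[C@@H]1C2(OCCO2)[C@@H](C)[C@H](C(CC)C(=O)OC)[C@H]1C(=O)/C=C(CC)/C=C/c1ccccc1 | intermediate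
20 | (7S) tertiary hydroxy ester, formed as its cerium alkoxide (C7: OH, Me, dienyl; C4 epimers) | CC[C@@H]1C2(OCCO2)[C@@H](C)[C@H](C(CC)C(=O)OC)[C@H]1[C@@](C)(/C=C(CC)/C=C/c1ccccc1)O | intermediate (not isolated)
21 | ketal-protected δ-lactone C4–C(=O)–O–C7, trans-fused to the cyclopentane (1α-Et, 3β-Me, 3aβ-H, 7aα-H); C7 (S) carries β-Me and the α (1E,3E)-2-ethyl-4-phenylbuta-1,3-dienyl arm, cis to C7a–H; C4 epimers | CC[C@@H]1C3(OCCO3)[C@@H](C)[C@H]2[C@H]1[C@@](C)(/C=C(CC)/C=C/c1ccccc1)OC(=O)C2CC | intermediate
22 | tert-butyldimethylsilyl ketene acetal of 21 (C4=C(OTBS)–O) | CC[C@@H]1C3(OCCO3)[C@@H](C)[C@H]2[C@H]1[C@@](C)(/C=C(CC)/C=C/c1ccccc1)OC(O[Si](C)(C)C(C)(C)C)=C2CC | intermediate (not isolated)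
23 | tert-butyldimethylsilyl ester of 24 | CC[C@@H]1C3(OCCO3)[C@@H](C)[C@H]2[C@H]1C(C)=C[C@@](/C=C/c1ccccc1)(CC)[C@]2(CC)C(=O)O[Si](C)(C)C(C)(C)C | intermediate (not isolated)
24 | C2 ethylene ketal of the target acid (4β-CO2H, 4α-Et, 5β-styryl, 5α-Et) | CC[C@@H]1C3(OCCO3)[C@@H](C)[C@H]2[C@H]1C(C)=C[C@@](/C=C/c1ccccc1)(CC)[C@]2(CC)C(=O)O | intermediate
25 | (1S,3S,3aR,4R,5S,7aR)-1,4,5-triethyl-3,7-dimethyl-2-oxo-5-[(E)-2-phenylethenyl]-2,3,3a,4,5,7a-hexahydro-1H-indene-4-carboxylic acid | CC[C@@H]1C(=O)[C@@H](C)[C@H]2[C@H]1C(C)=C[C@@](/C=C/c1ccccc1)(CC)[C@]2(CC)C(=O)O | target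

Total step count: 13. Longest linear sequence: 11 steps (steps 1, 2, 3, 5, 6, 7, 9, 10, 11, 12, 13); steps 4 and 8 are side branches.

Steps most likely to fail

1. Step 12. The boat-type transition state may be out of reach: the trans-fused cyclopentane on the C3a–C7a bridge resists the near-eclipsed geometry the boat demands, and both bond-forming termini are fully substituted. Ionisation of the tertiary dienylic C7–O bond, elimination or ring opening to a ketene could then overtake the sigmatropic shift. Fallback (from 19, back at 24): the methylcerium addition to 19 is run as in step 11, but the cerium alkoxide is trapped at −78 °C with methyl chloroformate before it lactonises, giving the C7 methyl carbonate F1. LDA/TBSCl (THF–DMPU, −78 °C) converts its C4 methyl ester into the silyl ketene acetal F2. ZnBr2 in CH2Cl2 then ionises the dienylic carbonate, and the ketene acetal closes the carbocycle at C5 by an intramolecular Mukaiyama-type SN1′ alkylation, which needs no bicyclic boat, to give the methyl ester F3. LiI in hot pyridine dealkylates this hindered ester to 24. The C4/C5 sense would then depend on a chair-like ionic closure and is less secure than in the pericyclic step.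

2. Step 11. The facial selectivity of the methyl addition may be opposite to, or weaker than, the Felkin–Anh prediction, because both flanks of C7a carry a trans substituent and differ only in the size of that substituent. Fallback (from 13, back at 21): MeMgBr adds to aldehyde 13 (THF, −78 °C) to give the methyl carbinol F4, and Dess–Martin oxidation gives the methyl ketone F5. The dienyllithium F6 (from 16 and t-BuLi, Et2O, −78 °C, used with LaCl3·2LiCl as additive) is then added to F5. With the two carbon groups entering in the opposite order, the same facial bias leads to the other C7 epimer, whose alkoxide (that of 20) lactonises to 21.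

3. Step 5. Proton transfer between the ammonium enolate and the product ketone may scramble the enolate regiochemistry or cause over-methylation, and the alkylation may not be fully anti. Fallback (from 6, back at 10): the methyl group is installed before the Michael step. Iodination of 6 (I2, pyridine) gives the C3-iodo enone F7, and Negishi coupling with MeZnCl and Pd(PPh3)4 gives the C3-methyl enone F8. Mukaiyama–Michael addition of 8 then gives the tetrasubstituted enol silane F9, which is protonated on acidic work-up, C3 settling as the trans ketone, to give 10.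

Further compounds
F1 | step 12 | C7 methyl carbonate of hydroxy ester 20 | CC[C@@H]1C2(OCCO2)[C@@H](C)[C@H](C(CC)C(=O)OC)[C@H]1[C@@](C)(/C=C(CC)/C=C/c1ccccc1)OC(=O)OC
F2 | step 12 | tert-butyldimethylsilyl ketene acetal of the C4 methyl ester of F1 | CC[C@@H]1C2(OCCO2)[C@@H](C)[C@H](C(CC)=C(OC)O[Si](C)(C)C(C)(C)C)[C@H]1[C@@](C)(/C=C(CC)/C=C/c1ccccc1)OC(=O)OC
F3 | step 12 | methyl ester of 24 | CC[C@@H]1C3(OCCO3)[C@@H](C)[C@H]2[C@H]1C(C)=C[C@@](/C=C/c1ccccc1)(CC)[C@]2(CC)C(=O)OC
F4 | step 11 | methyl carbinol from 13 (1-hydroxyethyl on C7a; carbinol epimers) | CC[C@@H]1C2(OCCO2)[C@@H](C)[C@H](C(CC)C(=O)OC)[C@H]1C(C)O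
F5 | step 11 | C7 methyl ketone (acetyl on C7a) | CC[C@@H]1C2(OCCO2)[C@@H](C)[C@H](C(CC)C(=O)OC)[C@H]1C(C)=O
F6 | step 11 | [(1E,3E)-2-ethyl-4-phenylbuta-1,3-dien-1-yl]lithium | [Li]/C=C(CC)/C=C/c1ccccc1
F7 | step 5 | (4S,5S)-4-ethenyl-5-ethyl-2-iodocyclopent-2-en-1-one | CC[C@@H]1C(=O)C(I)=C[C@H]1C=C
F8 | step 5 | (4R,5S)-4-ethenyl-5-ethyl-2-methylcyclopent-2-en-1-one | CC[C@@H]1C(=O)C(C)=C[C@H]1C=C
F9 | step 5 | C2=C3 trimethylsilyl enol ether of 10 | CC[C@@H]1C(O[Si](C)(C)C)=C(C)[C@H](C(CC)C(=O)OC)[C@H]1C=C
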